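**Retrosynthetic overview**
1. The target is gibberellin A(4) with water added across C16=C17, with 16-OH endo (toward the C9–C11–C12 bridge) and 16-CH3 exo (toward C14). Rings A, B, C, D and the lactone, with all eight ring stereocentres, are taken intact from gibberellin A(4), so no ring is formed in the route.
2. Key disconnection C16–CH3: exo-face methyl delivery to the C16 ketone of the 16-norketone by a cathodically driven samarium Barbier methylation, which creates the only new stereocentre. Capture of a heteroatom at a C16 cation or radical would also come from the exo face and give the C16 epimer.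
3. C16=O is traced back to the exocyclic methylene of gibberellin A(4) (ozonolysis).
4. 3-OH and 7-CO2H pass the organometallic step as triethylsilyl groups; all silyl groups are removed in the same flask after the methylation.

Assumption: gibberellin A(4), the fermentation-derived plant growth regulator sold in technical grade, is taken as the commercially available, inexpensive chiral starting material.

**Step 1**
Reactants: 1 gibberellin A(4)
Product: 3 gibberellin A(4) 16-norketone (17-nor-16-oxo acid), via spiro-ozonide 2 (not isolated)
Conditions: O3/O2, EtOAc, −78 °C; then PPh3 (1.2 equiv), −78 → 20 °C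
Reagents that add atoms: ozone, [O-][O+]=O
Why: Ozonolysis (Criegee mechanism) cleaves the only C=C bond, the 1,1-disubstituted C16=C17 methylene, to the C16 ketone and formaldehyde; the free 3-OH and CO2H are inert to O3 at −78 °C, and no stereocentre is touched because the neighbouring bridgehead C13–H cannot enolise.

**Step 2**
Reactants: 3 gibberellin A(4) 16-norketone
Product: 4 3-O-triethylsilyl 16-norketone triethylsilyl ester
Conditions: Et3SiCl (3 equiv), imidazole (6 equiv), DMF, 20 → 40 °C
Reagents that add atoms: chlorotriethylsilane, CC[Si](Cl)(CC)CC
Why: Corey-type silylation (chlorosilane/imidazole) caps the carboxylic acid and the hindered axial 3-hydroxyl, so that no acidic proton destroys the methylsamarium reagent and no free 3-alkoxide can start retro-aldol epimerisation at C3; imidazole is too weak a base to enolise the ketone, and no stereocentre is touched.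

**Step 3**
Reactants: 4 3-O-triethylsilyl 16-norketone triethylsilyl ester
Product: 7 (16S)-16-hydroxy-16,17-dihydrogibberellin A(4) (target CNP0343121.3), via diiodosamarium alkoxide 5 (not isolated), via tris-silyl ether 6 (not isolated)
Conditions: SmI2 (15 mol%), NiI2 (2 mol%), MeI (6 equiv), Me3SiCl (3 equiv), tetrabutylammonium hexafluorophosphate (0.1 M), THF, Zn anode, carbon-felt cathode, undivided cell, 5 mA cm−2, 3 F mol−1, 20 °C; then HF·pyridine, pyridine, THF, 0 → 20 °C
Reagents that add atoms: iodomethane, CI
Why: Proposed new method: a cathodically recycled SmI2/NiI2 catalyst pair is proposed to turn MeI into methylsamarium diiodide (zerovalent nickel formed at the cathode adds MeI oxidatively and hands the methyl to samarium, or two single-electron transfers from divalent samarium do the same), which adds to the C16 ketone in a Barbier-type 1,2-addition from the open exo face (the side of the one-carbon C14 bridge; the endo face is screened by the axial C11–H that points at the two-carbon C15–C16 bridge, as in bicyclo[3.2.1]octan-6-ones generally), so that CH3 ends exo and O endo (16S), after which Me3SiCl silylates the trivalent samarium alkoxide to release the metal for re-reduction at the cathode while the zinc anode balances the charge, and buffered HF finally strips the three silyl groups; the closest known reaction types are the stoichiometric samarium Barbier reaction of ketones with alkyl iodides (including its NiI2-accelerated form) and samarium-electrocatalysed ketyl couplings with chlorosilane turnover, and what is new is their merger into an electrocatalytic C-methylation and its use on a bridged ketone that carries a lactone and a silyl ester.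

**Compound list**
1 | gibberellin A(4): 3β-hydroxy-16-methylene C19-gibberellin 19,10-lactone 7-oic acid (ent-3α,10β-dihydroxy-20-norgibberell-16-ene-7,19-dioic acid 19,10-lactone), natural configuration 3S,4S,5R,6S,8R,9R,10R,13R (gibberellane numbering) | C[C@@]12C(=O)O[C@]3(CC[C@@H]1O)[C@@H]1CC[C@@H]4C[C@]1(CC4=C)[C@@H](C(=O)O)[C@@H]32 | starting material
2 | spiro secondary ozonide of 1: C16 and C17 joined in a 1,2,4-trioxolane (C16–O–O–C17H2–O–C16), rest as in 1, either configuration at the spiro carbon C16 | C[C@@]12C(=O)O[C@]3(CC[C@@H]1O)[C@@H]1CC[C@@H]4C[C@]1(CC45OCOO5)[C@@H](C(=O)O)[C@@H]32 | intermediate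
3 | gibberellin A(4) 16-norketone: 1 with C16=CH2 replaced by C16=O (17-nor-16-oxo), 3β-OH and 7-CO2H free, ring stereocentres as in 1 | C[C@@]12C(=O)O[C@]3(CC[C@@H]1O)[C@@H]1CC[C@@H]4C[C@]1(CC4=O)[C@@H](C(=O)O)[C@@H]32 | intermediate
4 | 3 with the 3β-OH as triethylsilyl ether and the 7-CO2H as triethylsilyl ester | C[C@@]12C(=O)O[C@]3(CC[C@@H]1O[Si](CC)(CC)CC)[C@@H]1CC[C@@H]4C[C@]1(CC4=O)[C@@H](C(=O)O[Si](CC)(CC)CC)[C@@H]32 | intermediate
5 | diiodosamarium alkoxide: 4 after exo-face addition of CH3 to C16; C16 carries CH3 (exo, toward C14) and O–SmI2 (endo, toward the C9–C11–C12 bridge; trivalent samarium), 16S | C[C@@]12C(=O)O[C@]3(CC[C@@H]1O[Si](CC)(CC)CC)[C@@H]1CC[C@@H]4C[C@]1(C[C@]4(C)O[Sm](I)I)[C@@H](C(=O)O[Si](CC)(CC)CC)[C@@H]32 | intermediate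
6 | tris-silyl ether: as 5 with O–SiMe3 in place of O–SmI2 (16S) | C[C@@]12C(=O)O[C@]3(CC[C@@H]1O[Si](CC)(CC)CC)[C@@H]1CC[C@@H]4C[C@]1(C[C@]4(C)O[Si](C)(C)C)[C@@H](C(=O)O[Si](CC)(CC)CC)[C@@H]32 | intermediate
7 | target CNP0343121.3: (16S)-16-hydroxy-16,17-dihydrogibberellin A(4), 16-OH endo (toward the C9–C11–C12 bridge), 16-CH3 exo (toward C14); 3S,4S,5R,6S,8R,9R,10R,13R,16S | C[C@@]12C(=O)O[C@]3(CC[C@@H]1O)[C@@H]1CC[C@@H]4C[C@]1(C[C@]4(C)O)[C@@H](C(=O)O)[C@@H]32 | target

**Step count and risks**
Total step count: 3. Longest linear sequence: 3 steps (1 → 3 → 4 → 7).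

The three steps most likely to fail, most risky first:

Step 3 (the proposed electrocatalytic methylation). Possible failures are:
- slow activation of MeI without a strongly donating co-solvent;
- transfer of the methyl group to silicon instead of to the ketone;
- enolisation toward C15 with trapping as a silyl enol ether;
- ketyl-type reduction of the ketone;
- plating of zinc at the cathode in competition with samarium turnover, for which a magnesium or aluminium anode or a divided cell would be tried first.

A minor C16 epimer (methyl endo) would be removed by chromatography or crystallisation of 7. The fallback uses known chemistry, sets out from 4 and comes back to the route at 7. It gives up electrosynthesis and catalytic samarium for a preformed stoichiometric organocerium reagent, methylcerium dichloride MeCeCl2 (MeLi and anhydrous CeCl3, THF, −78 °C). This is an Imamoto-type 1,2-addition with a non-basic reagent, so the hindered enolisable ketone is methylated from the same exo face without touching the lactone or the silyl ester. After a cold quench with AcOH it gives the bis-triethylsilyl carbinol F1. HF·pyridine (pyridine, THF, 0 → 20 °C) then removes both silyl groups to give 7.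

Step 2 (double silylation). The axial 3-OH next to the quaternary C4 may silylate sluggishly, and forcing reagents in the presence of the ketone could form a silyl enol ether. The silyl ester is also moisture-sensitive, so 4 is taken on after a non-aqueous work-up. The fallback changes the order of events, sets out from 1 and comes back at 4. Compound 1 is silylated before any ketone exists (Et3SiOTf, 2,6-lutidine, CH2Cl2, −78 → 0 °C), where a silyl triflate can be used safely, to give the bis-triethylsilyl gibberellin F2. Ozonolysis (O3, CH2Cl2, −78 °C; then Me2S) through the spiro-ozonide F3 then delivers 4.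

Step 1 (ozonolysis). The hindered ozonide may be slow to reduce, and excess ozone could oxidise the carbinol C3–H. The fallback replaces ozone by osmylation and glycol cleavage, sets out from 1 and comes back at 3. OsO4 (2 mol%) with N-methylmorpholine N-oxide (acetone–water, 20 °C) dihydroxylates the methylene from the exo face to the 16,17-diol F4, and NaIO4 (THF–water, 20 °C) cleaves the glycol to 3.

**Further compounds**
F1 | step 3 | bis-triethylsilyl carbinol: 3-O-triethylsilyl-(16S)-16-hydroxy-16,17-dihydrogibberellin A(4) triethylsilyl ester (16-OH endo, 16-CH3 exo) | C[C@@]12C(=O)O[C@]3(CC[C@@H]1O[Si](CC)(CC)CC)[C@@H]1CC[C@@H]4C[C@]1(C[C@]4(C)O)[C@@H](C(=O)O[Si](CC)(CC)CC)[C@@H]32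
F2 | step 2 | bis-triethylsilyl gibberellin: 3-O-triethylsilyl gibberellin A(4) triethylsilyl ester | C[C@@]12C(=O)O[C@]3(CC[C@@H]1O[Si](CC)(CC)CC)[C@@H]1CC[C@@H]4C[C@]1(CC4=C)[C@@H](C(=O)O[Si](CC)(CC)CC)[C@@H]32
F3 | step 2 | spiro-ozonide of F2 (1,2,4-trioxolane on C16/C17, either configuration at the spiro carbon) | C[C@@]12C(=O)O[C@]3(CC[C@@H]1O[Si](CC)(CC)CC)[C@@H]1CC[C@@H]4C[C@]1(CC45OCOO5)[C@@H](C(=O)O[Si](CC)(CC)CC)[C@@H]32
F4 | step 1 | gibberellin A(4) 16,17-diol (16R; 16-OH exo, CH2OH endo) | C[C@@]12C(=O)O[C@]3(CC[C@@H]1O)[C@@H]1CC[C@@H]4C[C@]1(C[C@@]4(CO)O)[C@@H](C(=O)O)[C@@H]32
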